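Time was the first setting I turned by hand. In the dusk run the substrate left fell from 50.8% of the charge at 40.0 min to 24.6% at 80.0 min, and the square of the first fraction is 25.8%, so I read the decay as pseudo-first-order with a time constant of 57.0 min.

Catalyst came next. By hand, more catalyst should run the same clock faster in proportion, so I multiplied each run time by its catalyst charge over the dusk charge. For the flask this gives 40.0 min, and I call this scaled clock the dusk-equivalent time. The midnight run tests it: its last reading, at 80.0 min, scales to 36.3 min, where the dusk decay gives 53.0% left. The reading was 54.8%, a gap of 1.8 percentage points against a scatter of 0.3 points, so the scaling is good but not exact.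

The substrate and reagent charges were the same in both runs and in the flask, so the two runs offer no comparison for turning them. The flask's scaled clock lands on the dusk reading at 40.0 min, so I reckoned 49.2% reacted. The runs do not show bound reagent, so I set no figure of my own on that share.

| flask | substrate | reagent | free catalyst | remark | time |
|---|---|---|---|---|---|
| midnight | 0.10 M | 0.12 M | 3.4 mM | run made earlier |  |
| dusk | 0.10 M | 0.12 M | 7.5 mM | run made earlier |  |
| flask | 0.10 M | 0.120 M | 5.0 mM |  | 1.0 h |

| run | time / min | substrate / % | product / % |
|---|---|---|---|
| midnight | 15.0 | 89.3 | 8.9 |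
| midnight | 30.0 | 79.8 | 18.4 |
| midnight | 40.0 | 74.4 | 23.7 |
| midnight | 60.0 | 63.8 | 34.8 |
| midnight | 80.0 | 54.8 | 43.4 |
| dusk | 6.00 | 90.0 | 7.1 |
| dusk | 10.0 | 84.4 | 13.1 |
| dusk | 20.0 | 71.2 | 25.1 |
| dusk | 40.0 | 50.8 | 45.9 |
| dusk | 80.0 | 24.6 | 72.2 |

(each reading ± 0.3 percentage points)

* part of the substrate that has reacted at 1.0 h
* share of the unused reagent that is free and not bound as idle adduct, at 1.0 h

- the earlier runs do not show how much of reagent is bound; that part of a forecast is a guess

The forecast gave 49% reacted and 97% of the unused reagent free, and said of that share: “The runs don't establish this.”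

The flask gave 49.0% reacted and 66.1% free.

    substrate + free catalyst → catalyst intermediate A (k = 4.03 M⁻¹ min⁻¹)
    catalyst intermediate A → catalyst intermediate B (k = 1.54 min⁻¹)
    reagent + catalyst intermediate B → catalyst intermediate C (k = 10.7 M⁻¹ min⁻¹)
    catalyst intermediate C → by-product + catalyst intermediate D (k = 17.6 min⁻¹)
    catalyst intermediate D ⇌ free catalyst + product (K = 0.890 M, k = 1.31 min⁻¹)
    reagent + by-product ⇌ idle adduct, settled at all times (K = 22.4 M⁻¹)

At 1.00 h the flask held idle adduct equal to 20.5% of the reagent charge beside 39.9% free, and there the forecast's share parted from the flask. Substrate remained in the flask at that time because of the length of the run: 49.0% had reacted, against >99.9% in the same flask left to 10.0 h, and its dusk-equivalent time of 40.0 min is 0.702 of the time constant. The neighbour with 0.013 M of catalyst has a dusk-equivalent time of 104 min, so the decay gives 83.8% reacted, and that neighbour reacted 84.6%.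

The numbers in the tables are simulated for an exercise; scatter was added.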